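**Plan**

1. Retrosynthesis: remove the primary acetate and the enal oxidation level, then cut C1–C1′ (ring-A carbinol carbon to the side-chain CH2) together with the lactone O2–C3 bond. This gives the 2-acetoxy-5-formyl-dihydropyran 15 and the silyl dienol ether 17 of (E)-2-methylbut-2-enal.
2. Open 15 at O7 to an aldehyde plus a 2-substituted malondialdehyde (tris-acetal 13). 13 comes from a γ-nitro aldehyde by one-carbon homologation, C-formylation and Nef reaction. Cut C4a–C5 last (Michael) to methyl 4-oxobutanoate 8 and nitrodiene 7.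
3. Forward order: chain (C4a–C5) first, then ring B (the dihydropyran, steps 7–8), then the fragment union that forms C1–C1′ and closes ring A (δ-lactone), then reduction and acetylation.
4. Enabling feature: C1 is the carbonyl carbon of a vinylogous formate (O=C1–C8a=C8–O7) and lies 1,5 to the ester carbonyl C3 on the C4a arm. C1′–C4′ is the γ-terminus of a tiglaldehyde dienolate, so one γ-selective aldol can set C1, the E-alkene and the lactone.
5. Stereochemistry: C4a/C5 from the (R)-diarylprolinol silyl ether Michael addition (syn). C6 from anomeric acetylation trans to C5. C1 from a chiral oxazaborolidinone, expected to match the substrate bias. E-olefin from the s-trans dienol ether.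

Key step: step 10

Remark: locants for 19–21 follow the pyrano[3,4-c]pyran skeleton (C1 carbinol carbon, O2, C3 lactone carbonyl, C4, C4a, C5, C6 acetal carbon, O7, C8, C8a). Compounds 14, 15 and 18 are numbered as 3,4-dihydro-2H-pyrans. Enol ether 10 and lactol 14 are carried as E/Z and anomeric mixtures that converge in the following step.

**Route**

Step 1
Reactants: 1 2-(2-bromoethyl)-2-methyl-1,3-dioxolane; 2 2,3-dibromoprop-1-ene
Product: 4 2-(4-bromopent-4-en-1-yl)-2-methyl-1,3-dioxolane, via Grignard reagent 3 (not isolated)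
Conditions: Mg, THF, 25 °C; then 2, CuI (5 mol %), THF, −20 to 0 °C
Reagents that add atoms: none
Why: Copper-catalysed allylic substitution of a Grignard reagent on 2,3-dibromopropene (SN2 and SN2′ give the same product) should leave the vinylic bromide untouched; no stereocentre is formed.

Step 2
Reactants: 4 2-(4-bromopent-4-en-1-yl)-2-methyl-1,3-dioxolane; 5 (E)-N,N-dimethyl-2-nitroethenamine
Product: 7 2-methyl-2-[(5E)-4-methylidene-6-nitrohex-5-en-1-yl]-1,3-dioxolane, via alkenylmagnesium bromide 6 (not isolated)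
Conditions: Mg, THF, 45 °C; then 5, THF, −20 °C; aq. AcOH, 0 °C
Reagents that add atoms: none
Why: Addition–elimination of the alkenyl Grignard reagent on the nitroenamine (conjugate addition, then loss of dimethylamine on acidification) should give the E-nitroalkene under thermodynamic control.

Step 3
Reactants: 7 2-methyl-2-[(5E)-4-methylidene-6-nitrohex-5-en-1-yl]-1,3-dioxolane; 8 methyl 4-oxobutanoate
Product: 9 methyl (3S,4R)-3-formyl-5-methylidene-8-(2-methyl-1,3-dioxolan-2-yl)-4-(nitromethyl)octanoate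
Conditions: (R)-α,α-diphenylprolinol trimethylsilyl ether (10 mol %), 4-nitrophenol (10 mol %), PhMe, 0 °C
Reagents that add atoms: none
Why: Enamine-catalysed Michael addition of an aldehyde to a nitroalkene; the E-enamine, shielded on one face by the diaryl(silyloxy)methyl group, should add 1,4 through the usual synclinal transition state and set both centres syn (future C4a and C5), with the (R)-catalyst giving the (3S,4R) series.

Step 4
Reactants: 9 methyl (3S,4R)-3-formyl-5-methylidene-8-(2-methyl-1,3-dioxolan-2-yl)-4-(nitromethyl)octanoate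
Product: 10 methyl (3S,4R)-3-(2-methoxyethenyl)-5-methylidene-8-(2-methyl-1,3-dioxolan-2-yl)-4-(nitromethyl)octanoate (E/Z mixture)
Conditions: MeOCH2PPh3Cl (3 equiv), KHMDS (2.8 equiv), THF, −78 to 0 °C; aq. NH4Cl
Reagents that add atoms: (methoxymethyl)triphenylphosphonium chloride, COC[P+](c1ccccc1)(c1ccccc1)c1ccccc1.[Cl-]
Why: Wittig methoxymethylenation (one-carbon homologation to an enol ether); excess ylide compensates for reversible deprotonation of the nitromethyl group, and the α-stereocentre should survive at low temperature.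

Step 5
Reactants: 10 methyl (3S,4R)-3-(2-methoxyethenyl)-5-methylidene-8-(2-methyl-1,3-dioxolan-2-yl)-4-(nitromethyl)octanoate
Product: 11 methyl (3S,4R)-5-methylidene-8-(2-methyl-1,3-dioxolan-2-yl)-4-(nitromethyl)-3-(1,1,3,3-tetramethoxypropan-2-yl)octanoate
Conditions: HC(OMe)3 (10 equiv), BF3·OEt2 (10 mol %), CH2Cl2, −45 °C; Et3N quench
Reagents that add atoms: trimethyl orthoformate, COC(OC)OC
Why: Lewis-acid-catalysed addition of a dialkoxycarbenium ion to the β-carbon of the enol ether (orthoformate–enol ether condensation) should give the malondialdehyde bis(dimethyl acetal); no stereocentre is formed because the two acetal arms are identical.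

Step 6
Reactants: 11 methyl (3S,4R)-5-methylidene-8-(2-methyl-1,3-dioxolan-2-yl)-4-(nitromethyl)-3-(1,1,3,3-tetramethoxypropan-2-yl)octanoate
Product: 13 methyl (3S,4R)-4-(dimethoxymethyl)-5-methylidene-8-(2-methyl-1,3-dioxolan-2-yl)-3-(1,1,3,3-tetramethoxypropan-2-yl)octanoate, via sodium nitronate 12 (not isolated)
Conditions: NaOMe, MeOH, 0 °C; then added to H2SO4/MeOH, −40 °C; NaHCO3
Reagents that add atoms: methanol, CO
Why: A Nef reaction run in methanol should convert the primary nitronate into the aldehyde dimethyl acetal without touching the adjacent stereocentre, which is not acidic.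

Step 7
Reactants: 13 methyl (3S,4R)-4-(dimethoxymethyl)-5-methylidene-8-(2-methyl-1,3-dioxolan-2-yl)-3-(1,1,3,3-tetramethoxypropan-2-yl)octanoate
Product: 14 methyl 2-[(3R,4S)-5-formyl-2-hydroxy-3-(6-oxohept-1-en-2-yl)-3,4-dihydro-2H-pyran-4-yl]acetate (anomeric mixture)
Conditions: 1 M HCl, THF, 23 °C
Reagents that add atoms: water, O
Why: Acetal and ketal hydrolysis releases the ketone and a 2-substituted malondialdehyde whose enol oxygen closes on the third aldehyde (six-membered lactol, ring–chain tautomerism toward the vinylogous formate); any epimerisation at C3 through the open aldehyde would favour the wanted 3,4-trans isomer.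

Step 8
Reactants: 14 methyl 2-[(3R,4S)-5-formyl-2-hydroxy-3-(6-oxohept-1-en-2-yl)-3,4-dihydro-2H-pyran-4-yl]acetate
Product: 15 methyl 2-[(2R,3R,4S)-2-acetoxy-5-formyl-3-(6-oxohept-1-en-2-yl)-3,4-dihydro-2H-pyran-4-yl]acetate
Conditions: Ac2O, pyridine, DMAP (cat.), CH2Cl2, 0 °C
Reagents that add atoms: acetic anhydride, CC(=O)OC(C)=O
Why: O-Acylation of the equilibrating lactol; the acetate should settle pseudo-axial (anomeric effect) and anti to the C3 alkenyl group, which is the 2,3-trans (2R) acetate.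

Step 9
Reactants: 16 (E)-2-methylbut-2-enal
Product: 17 tert-butyl(dimethyl){[(1E)-2-methylbuta-1,3-dien-1-yl]oxy}silane
Conditions: TBSOTf, Et3N, CH2Cl2, 0 to 23 °C
Reagents that add atoms: tert-butyldimethylsilyl trifluoromethanesulfonate, CC(C)(C)[Si](C)(C)OS(=O)(=O)C(F)(F)F
Why: Soft enolisation with O-silylation (silyl dienol ether formation) removes a γ-methyl hydrogen and should give the 1E diene with the silyloxy group anti to the vinyl group.

Step 10
Reactants: 15 methyl 2-[(2R,3R,4S)-2-acetoxy-5-formyl-3-(6-oxohept-1-en-2-yl)-3,4-dihydro-2H-pyran-4-yl]acetate; 17 tert-butyl(dimethyl){[(1E)-2-methylbuta-1,3-dien-1-yl]oxy}silane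
Product: 19 (1S,4aS,5R,6R)-1-[(2E)-3-methyl-4-oxobut-2-en-1-yl]-3-oxo-5-(6-oxohept-1-en-2-yl)-4,4a,5,6-tetrahydro-1H,3H-pyrano[3,4-c]pyran-6-yl acetate, via hydroxy ester 18 (not isolated)
Conditions: preformed (4R)-4-(1H-indol-3-ylmethyl)-3-(4-methylbenzenesulfonyl)-2-phenyl-1,3,2-oxazaborolidin-5-one (1.1 equiv), i-PrOH (1.1 equiv), EtCN, −78 °C; aq. NaHCO3; then 2-hydroxypyridine (20 mol %), PhMe, 45 °C
Reagents that add atoms: none
Why: The chiral boron Lewis acid binds the formyl oxygen of 15 and the terminal CH2 of 17 attacks the carbonyl carbon in an open transition state, with isopropanol taking over the silyl group (vinylogous Mukaiyama aldol; closest known type is the oxazaborolidinone-promoted vinylogous Mukaiyama aldol of aldehyde-derived silyl dienol ethers). The s-trans diene and its 2-methyl group direct attack to the γ-carbon and should deliver the (E)-2-methyl enal. The freed C1 hydroxyl then closes the δ-lactone by 6-exo-trig acyl substitution on the methyl ester of the neighbouring acetate arm. The new C1 centre is set by the D-tryptophan-derived reagent, which should expose the Si face of the aldehyde (mirror image of the L-series preference), and the substrate should push the same way because the pseudo-axial CH2CO2Me group on C4 of the pyran blocks the Re face of the s-trans formyl group. The step needs 1,2- over 1,4-addition (C6 of the pyran is the vinylogous site) and aldehyde over ketone selectivity; both rest on the aldehyde-specific two-point binding of the boron reagent (B–O and formyl C–H···O) at −78 °C.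

Step 11
Reactants: 19 (1S,4aS,5R,6R)-1-[(2E)-3-methyl-4-oxobut-2-en-1-yl]-3-oxo-5-(6-oxohept-1-en-2-yl)-4,4a,5,6-tetrahydro-1H,3H-pyrano[3,4-c]pyran-6-yl acetate
Product: 20 (1S,4aS,5R,6R)-1-[(2E)-4-hydroxy-3-methylbut-2-en-1-yl]-3-oxo-5-(6-oxohept-1-en-2-yl)-4,4a,5,6-tetrahydro-1H,3H-pyrano[3,4-c]pyran-6-yl acetate
Conditions: NaBH4 (0.5 equiv), MeOH/CH2Cl2 (1:4), −78 °C
Reagents that add atoms: none
Why: Chemoselective 1,2-reduction of the conjugated aldehyde by borohydride at low temperature, where the methyl ketone, lactone and acetate should react much more slowly; no stereocentre changes.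

Step 12
Reactants: 20 (1S,4aS,5R,6R)-1-[(2E)-4-hydroxy-3-methylbut-2-en-1-yl]-3-oxo-5-(6-oxohept-1-en-2-yl)-4,4a,5,6-tetrahydro-1H,3H-pyrano[3,4-c]pyran-6-yl acetate
Product: 21 (1S,4aS,5R,6R)-1-[(2E)-4-acetoxy-3-methylbut-2-en-1-yl]-3-oxo-5-(6-oxohept-1-en-2-yl)-4,4a,5,6-tetrahydro-1H,3H-pyrano[3,4-c]pyran-6-yl acetate
Conditions: Ac2O, pyridine, DMAP (cat.), CH2Cl2, 0 °C
Reagents that add atoms: acetic anhydride, CC(=O)OC(C)=O
Why: Acetylation of the primary allylic alcohol under basic conditions, which should leave the acid-labile enol ether and acetal acetate untouched.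

**Compound list**

1 | 2-(2-bromoethyl)-2-methyl-1,3-dioxolane | CC1(CCBr)OCCO1 | starting material
2 | 2,3-dibromoprop-1-ene | C=C(Br)CBr | starting material
3 | [2-(2-methyl-1,3-dioxolan-2-yl)ethyl]magnesium bromide | CC1(CC[Mg]Br)OCCO1 | intermediate
4 | 2-(4-bromopent-4-en-1-yl)-2-methyl-1,3-dioxolane | C=C(Br)CCCC1(C)OCCO1 | intermediate
5 | (E)-N,N-dimethyl-2-nitroethenamine | CN(C)/C=C/[N+](=O)[O-] | starting material
6 | [5-(2-methyl-1,3-dioxolan-2-yl)pent-1-en-2-yl]magnesium bromide | C=C([Mg]Br)CCCC1(C)OCCO1 | intermediate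
7 | 2-methyl-2-[(5E)-4-methylidene-6-nitrohex-5-en-1-yl]-1,3-dioxolane | C=C(/C=C/[N+](=O)[O-])CCCC1(C)OCCO1 | intermediate
8 | methyl 4-oxobutanoate | COC(=O)CCC=O | starting material
9 | methyl (3S,4R)-3-formyl-5-methylidene-8-(2-methyl-1,3-dioxolan-2-yl)-4-(nitromethyl)octanoate | C=C(CCCC1(C)OCCO1)[C@H](C[N+](=O)[O-])[C@H](CC(=O)OC)C=O | intermediate
10 | methyl (3S,4R)-3-(2-methoxyethenyl)-5-methylidene-8-(2-methyl-1,3-dioxolan-2-yl)-4-(nitromethyl)octanoate (E/Z mixture) | C=C(CCCC1(C)OCCO1)[C@H](C[N+](=O)[O-])[C@H](CC(=O)OC)C=COC | intermediate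
11 | methyl (3S,4R)-5-methylidene-8-(2-methyl-1,3-dioxolan-2-yl)-4-(nitromethyl)-3-(1,1,3,3-tetramethoxypropan-2-yl)octanoate | C=C(CCCC1(C)OCCO1)[C@H](C[N+](=O)[O-])[C@H](CC(=O)OC)C(C(OC)OC)C(OC)OC | intermediate
12 | sodium nitronate of 11 | C=C(CCCC1(C)OCCO1)[C@H](C=[N+]([O-])[O-])[C@H](CC(=O)OC)C(C(OC)OC)C(OC)OC.[Na+] | intermediate
13 | methyl (3S,4R)-4-(dimethoxymethyl)-5-methylidene-8-(2-methyl-1,3-dioxolan-2-yl)-3-(1,1,3,3-tetramethoxypropan-2-yl)octanoate | C=C(CCCC1(C)OCCO1)[C@H](C(OC)OC)[C@H](CC(=O)OC)C(C(OC)OC)C(OC)OC | intermediate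
14 | methyl 2-[(3R,4S)-5-formyl-2-hydroxy-3-(6-oxohept-1-en-2-yl)-3,4-dihydro-2H-pyran-4-yl]acetate (anomeric mixture) | C=C(CCCC(C)=O)[C@@H]1C(O)OC=C(C=O)[C@H]1CC(=O)OC | intermediate
15 | methyl 2-[(2R,3R,4S)-2-acetoxy-5-formyl-3-(6-oxohept-1-en-2-yl)-3,4-dihydro-2H-pyran-4-yl]acetate | C=C(CCCC(C)=O)[C@@H]1[C@@H](OC(C)=O)OC=C(C=O)[C@H]1CC(=O)OC | intermediate
16 | (E)-2-methylbut-2-enal | C/C=C(\C)C=O | starting material
17 | tert-butyl(dimethyl){[(1E)-2-methylbuta-1,3-dien-1-yl]oxy}silane | C=C/C(C)=C/O[Si](C)(C)C(C)(C)C | intermediate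
18 | methyl 2-[(2R,3R,4S)-2-acetoxy-5-[(1S,3E)-1-hydroxy-4-methyl-5-oxopent-3-en-1-yl]-3-(6-oxohept-1-en-2-yl)-3,4-dihydro-2H-pyran-4-yl]acetate | C=C(CCCC(C)=O)[C@@H]1[C@@H](OC(C)=O)OC=C([C@@H](O)C/C=C(\C)C=O)[C@H]1CC(=O)OC | intermediate
19 | (1S,4aS,5R,6R)-1-[(2E)-3-methyl-4-oxobut-2-en-1-yl]-3-oxo-5-(6-oxohept-1-en-2-yl)-4,4a,5,6-tetrahydro-1H,3H-pyrano[3,4-c]pyran-6-yl acetate | C=C(CCCC(C)=O)[C@@H]1[C@@H](OC(C)=O)OC=C2[C@H](C/C=C(\C)C=O)OC(=O)C[C@H]21 | intermediate
20 | (1S,4aS,5R,6R)-1-[(2E)-4-hydroxy-3-methylbut-2-en-1-yl]-3-oxo-5-(6-oxohept-1-en-2-yl)-4,4a,5,6-tetrahydro-1H,3H-pyrano[3,4-c]pyran-6-yl acetate | C=C(CCCC(C)=O)[C@@H]1[C@@H](OC(C)=O)OC=C2[C@H](C/C=C(\C)CO)OC(=O)C[C@H]21 | intermediate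
21 | (1S,4aS,5R,6R)-1-[(2E)-4-acetoxy-3-methylbut-2-en-1-yl]-3-oxo-5-(6-oxohept-1-en-2-yl)-4,4a,5,6-tetrahydro-1H,3H-pyrano[3,4-c]pyran-6-yl acetate | C=C(CCCC(C)=O)[C@@H]1[C@@H](OC(C)=O)OC=C2[C@H](C/C=C(\C)COC(C)=O)OC(=O)C[C@H]21 | target

Total step count: 12. Longest linear sequence: 11 steps (steps 1–8, then 10–12; step 9 is a one-step side branch).

**Steps most likely to fail**

Step 10. The silyl dienol ether may add in a conjugate sense at the enol-ether carbon of the vinylogous formate, the deactivated aldehyde may react too slowly, or facial selectivity may erode. The fallback makes the C1–CH2 bond in a closed six-membered transition state that can only add 1,2 and ignores the ketone. It sets out from 15: allylboration with allylboronic acid pinacol ester and (S)-TRIP phosphoric acid (5 mol %, PhMe, −30 °C) should give the homoallylic alcohol methyl 2-[(2R,3R,4S)-2-acetoxy-5-[(1S)-1-hydroxybut-3-en-1-yl]-3-(6-oxohept-1-en-2-yl)-3,4-dihydro-2H-pyran-4-yl]acetate F1. Lactonisation with catalytic 2-hydroxypyridine (PhMe, 45 °C) should give the allyl lactone (1S,4aS,5R,6R)-3-oxo-5-(6-oxohept-1-en-2-yl)-1-(prop-2-en-1-yl)-4,4a,5,6-tetrahydro-1H,3H-pyrano[3,4-c]pyran-6-yl acetate F2. Cross-metathesis of its monosubstituted alkene with methacrolein (second-generation ruthenium benzylidene catalyst, CH2Cl2, 40 °C) should install the (E)-2-methyl enal and return to the route at 19.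

Step 5. In the open-chain substrate the transient oxocarbenium ion can be captured by the 1,1-disubstituted alkene (Prins-type cyclisation to a cyclohexane) before methoxide transfer. The fallback closes the pyran before formylation. It sets out from 10: a Nef reaction in acidic methanol containing a trace of water, which also methanolyses the enol ether, should give the 2,6-dimethoxytetrahydropyran methyl 2-[(3R,4S)-2,6-dimethoxy-3-[5-(2-methyl-1,3-dioxolan-2-yl)pent-1-en-2-yl]oxan-4-yl]acetate F3. Acid-catalysed loss of methanol (TsOH cat., PhMe, reflux, methanol distilled off) should give the 2-methoxy-3,4-dihydro-2H-pyran methyl 2-[(3R,4R)-2-methoxy-3-[5-(2-methyl-1,3-dioxolan-2-yl)pent-1-en-2-yl]-3,4-dihydro-2H-pyran-4-yl]acetate F4. Vilsmeier–Haack formylation of the ring enol ether (POCl3, DMF, 0 °C; aq. NaOAc) should give methyl 2-[(3R,4S)-5-formyl-2-methoxy-3-[5-(2-methyl-1,3-dioxolan-2-yl)pent-1-en-2-yl]-3,4-dihydro-2H-pyran-4-yl]acetate F5; in the ring the alkene can reach the cation only through a bridged boat-like transition state. Aqueous acid (1 M HCl, THF) then hydrolyses the methyl acetal and the dioxolane and returns to the route at 14.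

Step 3. The 3-substituted nitrodiene may polymerise, or the enamine may add at the terminal CH2 (1,6-addition), which would lower both yield and stereocontrol. The fallback sets C4a/C5 on a lactone template and avoids all nitro chemistry. It sets out from 4: bromine–lithium exchange and borylation (t-BuLi, then i-PrOBpin, Et2O, −78 °C) should give the alkenyl boronate 4,4,5,5-tetramethyl-2-[5-(2-methyl-1,3-dioxolan-2-yl)pent-1-en-2-yl]-1,3,2-dioxaborolane F6. Rhodium-catalysed asymmetric 1,4-addition to furan-2(5H)-one ([Rh(cod)Cl]2, (R)-BINAP, aq. KOH, dioxane, 40 °C) should give (4R)-4-[5-(2-methyl-1,3-dioxolan-2-yl)pent-1-en-2-yl]oxolan-2-one F7. Enolate alkylation (LDA, methyl bromoacetate, THF, −78 °C) anti to the C4 substituent should give methyl 2-[(3S,4R)-4-[5-(2-methyl-1,3-dioxolan-2-yl)pent-1-en-2-yl]-2-oxooxolan-3-yl]acetate F8. DIBAL-H at −78 °C, where the γ-lactone should be reduced faster than the methyl ester, gives the lactol methyl 2-[(3S,4R)-2-hydroxy-4-[5-(2-methyl-1,3-dioxolan-2-yl)pent-1-en-2-yl]oxolan-3-yl]acetate F9. Wittig reaction with Ph3P=CHOMe gives methyl (3S,4R)-4-(hydroxymethyl)-3-(2-methoxyethenyl)-5-methylidene-8-(2-methyl-1,3-dioxolan-2-yl)octanoate F10. Buffered Dess–Martin oxidation gives methyl (3R,4R)-4-formyl-3-(2-methoxyethenyl)-5-methylidene-8-(2-methyl-1,3-dioxolan-2-yl)octanoate F11. Treatment with HC(OMe)3 and BF3·OEt2 then acetalises the aldehyde and formylates the enol ether in one operation and returns to the route at 13.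

**Further compounds**

F1 | step 10 | methyl 2-[(2R,3R,4S)-2-acetoxy-5-[(1S)-1-hydroxybut-3-en-1-yl]-3-(6-oxohept-1-en-2-yl)-3,4-dihydro-2H-pyran-4-yl]acetate | C=C(CCCC(C)=O)[C@@H]1[C@@H](OC(C)=O)OC=C([C@@H](O)CC=C)[C@H]1CC(=O)OC
F2 | step 10 | (1S,4aS,5R,6R)-3-oxo-5-(6-oxohept-1-en-2-yl)-1-(prop-2-en-1-yl)-4,4a,5,6-tetrahydro-1H,3H-pyrano[3,4-c]pyran-6-yl acetate | C=C(CCCC(C)=O)[C@@H]1[C@@H](OC(C)=O)OC=C2[C@H](CC=C)OC(=O)C[C@H]21
F3 | step 5 | methyl 2-[(3R,4S)-2,6-dimethoxy-3-[5-(2-methyl-1,3-dioxolan-2-yl)pent-1-en-2-yl]oxan-4-yl]acetate (mixture at C2 and C6) | C=C(CCCC1(C)OCCO1)[C@@H]1C(OC)OC(OC)C[C@H]1CC(=O)OC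
F4 | step 5 | methyl 2-[(3R,4R)-2-methoxy-3-[5-(2-methyl-1,3-dioxolan-2-yl)pent-1-en-2-yl]-3,4-dihydro-2H-pyran-4-yl]acetate (anomeric mixture) | C=C(CCCC1(C)OCCO1)[C@@H]1C(OC)OC=C[C@H]1CC(=O)OC
F5 | step 5 | methyl 2-[(3R,4S)-5-formyl-2-methoxy-3-[5-(2-methyl-1,3-dioxolan-2-yl)pent-1-en-2-yl]-3,4-dihydro-2H-pyran-4-yl]acetate (anomeric mixture) | C=C(CCCC1(C)OCCO1)[C@@H]1C(OC)OC=C(C=O)[C@H]1CC(=O)OC
F6 | step 3 | 4,4,5,5-tetramethyl-2-[5-(2-methyl-1,3-dioxolan-2-yl)pent-1-en-2-yl]-1,3,2-dioxaborolane | C=C(B1OC(C)(C)C(C)(C)O1)CCCC1(C)OCCO1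
F7 | step 3 | (4R)-4-[5-(2-methyl-1,3-dioxolan-2-yl)pent-1-en-2-yl]oxolan-2-one | C=C(CCCC1(C)OCCO1)[C@H]2CC(=O)OC2
F8 | step 3 | methyl 2-[(3S,4R)-4-[5-(2-methyl-1,3-dioxolan-2-yl)pent-1-en-2-yl]-2-oxooxolan-3-yl]acetate | C=C(CCCC1(C)OCCO1)[C@H]2[C@H](CC(=O)OC)C(=O)OC2
F9 | step 3 | methyl 2-[(3S,4R)-2-hydroxy-4-[5-(2-methyl-1,3-dioxolan-2-yl)pent-1-en-2-yl]oxolan-3-yl]acetate (anomeric mixture) | C=C(CCCC1(C)OCCO1)[C@H]2[C@H](CC(=O)OC)C(O)OC2
F10 | step 3 | methyl (3S,4R)-4-(hydroxymethyl)-3-(2-methoxyethenyl)-5-methylidene-8-(2-methyl-1,3-dioxolan-2-yl)octanoate (E/Z mixture) | C=C(CCCC1(C)OCCO1)[C@H](CO)[C@H](CC(=O)OC)C=COC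
F11 | step 3 | methyl (3R,4R)-4-formyl-3-(2-methoxyethenyl)-5-methylidene-8-(2-methyl-1,3-dioxolan-2-yl)octanoate (E/Z mixture) | C=C(CCCC1(C)OCCO1)[C@H](C=O)[C@H](CC(=O)OC)C=COC
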